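The benzene ring carries the hydroxyl group at C1 and the heneicosyl chain at C6 side by side, with the C2 methoxy group flanking C1. This ortho pair is treated as the footprint of an aryne: 3,5-dimethoxybenzyne, unsaturated between C1 and C6, takes up the C21 chain as a carbon nucleophile at C6 (the aryne carbon remote from the C2 methoxy group) and an oxygen electrophile at C1 in one flask. The precursor is 1-bromo-2-iodo-3,5-dimethoxybenzene; iodine–magnesium exchange and loss of MgBrCl release the aryne, n-heneicosylmagnesium bromide adds to forge the benzylic CH2–aryl bond, and the resulting C1 arylmagnesium is borylated and oxidised to the phenol.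

Key step: step 3

Remark: ring atoms are numbered as in the target name (C1 OH, C2 and C4 OMe, C6 chain); 1-bromoheneicosane (3) is taken as a purchasable long-chain bromide, and the excess of Grignard reagent 4 used in step 3 should end as 1-heneicosanol after the oxidative work-up and be removed by chromatography.

Step 1
Reactants: 1 1-bromo-3,5-dimethoxybenzene
Product: 2 1-bromo-2-iodo-3,5-dimethoxybenzene
Conditions: NIS (1.05 equiv), TFA (0.3 equiv), MeCN, 20 °C, dark
Reagents that add atoms: N-iodosuccinimide, O=C1CCC(=O)N1I
Why: Electrophilic aromatic iodination; C2 is para to one methoxy group and ortho to the other and is less hindered than C4, which is flanked by both methoxy groups, so a single iodine should enter beside the bromine.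

Step 2
Reactants: 3 1-bromoheneicosane
Product: 4 n-heneicosylmagnesium bromide (THF solution, titrated before use)
Conditions: Mg turnings (1.5 equiv), I2 (cat.), THF, 55 °C, slow addition of 3
Reagents that add atoms: magnesium, [Mg]
Why: Grignard reagent formation by insertion of magnesium into the primary C–Br bond; slow addition to excess metal at moderate dilution should suppress Wurtz coupling, and warm THF keeps the long-chain reagent in solution.

Step 3
Reactants: 2 1-bromo-2-iodo-3,5-dimethoxybenzene; 4 n-heneicosylmagnesium bromide
Product: 9 6-n-heneicosyl-2,4-dimethoxyphenol, via 2-bromo-4,6-dimethoxyphenylmagnesium chloride 5 (not isolated), via 3,5-dimethoxybenzyne 6 (not isolated), via 2-heneicosyl-4,6-dimethoxyphenylmagnesium bromide 7 (not isolated), via dimethyl 2-heneicosyl-4,6-dimethoxyphenylboronate 8 (not isolated)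
Conditions: i-PrMgCl·LiCl (1.05 equiv), THF, –20 °C; then 4 (2.0 equiv), –20 → 60 °C; then B(OMe)3 (4 equiv), 0 → 20 °C; then 30% aq H2O2, AcOH, 0 → 20 °C; Na2S2O3 quench
Reagents that add atoms: hydrogen peroxide, OO (the phenol oxygen of 9); isopropylmagnesium chloride–lithium chloride, CC(C)[Mg]Cl.[Li+].[Cl-] (Mg and Cl of 5 only); trimethyl borate, COB(OC)OC (boron and its methoxy groups in 8 only)
Why: Iodine–magnesium exchange at C2 of 2 (activated by the flanking bromine and methoxy group) gives aryl Grignard 5 at –20 °C, which on warming loses MgBrCl to give aryne 6; Grignard 4 then adds across the strained triple bond (carbomagnesiation) to form the benzylic CH2–aryl bond and aryl Grignard 7, which B(OMe)3 converts into boronate 8 and H2O2 oxidises to the phenol by 1,2-shift of the aryl group from boron to oxygen. The closest known reaction types are the carbomagnesiation of arynes and 3,4-pyridynes released from ortho-halo arylmagnesium species with electrophilic trapping of the new arylmagnesium, and the borylation–oxidation of aryl Grignard reagents to phenols. No ring is closed and no stereocentre is formed. The step needs regioselective addition to the unsymmetrical aryne: the σ-withdrawing methoxy group beside the triple bond distorts 6 so that the remote aryne carbon is the more linear and electrophilic one, and the carbanion (C–Mg) develops at the carbon next to the methoxy oxygen, where it is inductively stabilised and chelated, so the chain should enter meta to that methoxy group and the oxygen should end up between chain and methoxy group. It also needs chemoselectivity among the organomagnesium species: i-PrMgCl is consumed by the exchange before the aryne forms, and the unhindered primary alkyl Grignard 4, used in excess, should outrun the doubly ortho-substituted aryl Grignards 5 and 7 in capturing 6.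

Compound list
1 | 1-bromo-3,5-dimethoxybenzene | COc1cc(Br)cc(OC)c1 | starting material
2 | 1-bromo-2-iodo-3,5-dimethoxybenzene | COc1cc(OC)c(I)c(Br)c1 | intermediate
3 | 1-bromoheneicosane | CCCCCCCCCCCCCCCCCCCCCBr | starting material
4 | n-heneicosylmagnesium bromide | CCCCCCCCCCCCCCCCCCCCC[Mg]Br | intermediate
5 | (2-bromo-4,6-dimethoxyphenyl)magnesium chloride | COc1cc(OC)c([Mg]Cl)c(Br)c1 | intermediate
6 | 3,5-dimethoxybenzyne (1,2-didehydro-3,5-dimethoxybenzene) | COC1=CC#CC(OC)=C1 | intermediate
7 | (2-n-heneicosyl-4,6-dimethoxyphenyl)magnesium bromide | CCCCCCCCCCCCCCCCCCCCCc1cc(OC)cc(OC)c1[Mg]Br | intermediate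
8 | dimethyl (2-n-heneicosyl-4,6-dimethoxyphenyl)boronate | CCCCCCCCCCCCCCCCCCCCCc1cc(OC)cc(OC)c1B(OC)OC | intermediate
9 | 6-n-heneicosyl-2,4-dimethoxyphenol | CCCCCCCCCCCCCCCCCCCCCc1cc(OC)cc(OC)c1O | target

Total step count: 3. Longest linear sequence: 2 steps (step 1 then step 3, or step 2 then step 3).

Steps most likely to fail

Step 3. Three processes may defeat it: the loss of MgBrCl from 5 may be slow, so that aryl Grignards 5 and 7 compete with 4 for the aryne and oligoaryls form; β-hydride transfer from 4 may reduce the aryne; and 7 may be protonated before it is borylated, so that the oxygen is never installed. The fallback abandons the aryne and installs the two groups one after the other. It sets out from 1 and 4: Kumada–Corriu coupling with NiCl2(dppp) (divalent nickel, catalytic) in THF at 50 °C should give 1-n-heneicosyl-3,5-dimethoxybenzene F1. Bromination with NBS in MeCN at 0 °C should then occur para to one methoxy group and ortho to the chain, giving 2-bromo-1-n-heneicosyl-3,5-dimethoxybenzene F2. Bromine–lithium exchange with n-BuLi in THF at –60 °C should give (2-n-heneicosyl-4,6-dimethoxyphenyl)lithium F3, which is quenched with B(OMe)3. The fallback comes back to the route at boronate 8, which is oxidised to 9 as in step 3.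

Step 1. Iodination may also take place at C4 between the two methoxy groups, or a second iodine may enter, giving mixtures that are hard to separate. The fallback generates the aryne by deprotonation instead of halogenation and exchange. It sets out from 1: LiTMP (1.2 equiv) is added to 1 and 4 (2 equiv) in THF at –40 °C. Removal of the C2 proton between bromine and methoxy should give (2-bromo-4,6-dimethoxyphenyl)lithium F4, which loses LiBr on warming. The hindered amide should not add to the aryne, and lithiation at C4 is unproductive and should be returned by proton exchange with the amine. The fallback comes back to the route at aryne 6 and continues through 7 and 8 to 9 as in step 3.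

Step 2. Initiation on the waxy bromide may be sluggish, and Wurtz homocoupling or precipitation of the reagent may lower its titre. The fallback makes the organometallic by halogen–lithium exchange instead of metal insertion. It sets out from 3: Finkelstein reaction with NaI in refluxing acetone should give 1-iodoheneicosane F5. Iodine–lithium exchange with t-BuLi (2.1 equiv) in Et2O/pentane at –78 → –40 °C should give n-heneicosyllithium F6. Transmetalation with MgBr2·OEt2 brings the fallback back to the route at 4.

Further compounds
F1 | step 3 | 1-n-heneicosyl-3,5-dimethoxybenzene | CCCCCCCCCCCCCCCCCCCCCc1cc(OC)cc(OC)c1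
F2 | step 3 | 2-bromo-1-n-heneicosyl-3,5-dimethoxybenzene | CCCCCCCCCCCCCCCCCCCCCc1cc(OC)cc(OC)c1Br
F3 | step 3 | (2-n-heneicosyl-4,6-dimethoxyphenyl)lithium | CCCCCCCCCCCCCCCCCCCCCc1cc(OC)cc(OC)c1[Li]
F4 | step 1 | (2-bromo-4,6-dimethoxyphenyl)lithium | COc1cc(OC)c([Li])c(Br)c1
F5 | step 2 | 1-iodoheneicosane | CCCCCCCCCCCCCCCCCCCCCI
F6 | step 2 | n-heneicosyllithium | CCCCCCCCCCCCCCCCCCCCC[Li]
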